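Germacrane numbering: C1 furanone C=O, C2=C3 furanone alkene, C4(CH3)=C5, C6 lactone O-CH, C7 ring-fusion CH, C8 acyloxy CH, C9 CH2, C10 O-C(CH3), C11/C12/C13 methylene-lactone carbons. The rings are a γ-lactone, a 3(2H)-furanone and the ten-membered carbocycle C1-C10.
Enabling feature: the oxygenated carbons C1 and C8 are separated only by C10 and C9. With C8 as a ketone this is a 1,4-dicarbonyl array in which C9 and C10 are both enol carbons. The C9-C10 bond lies in the carbocycle and makes C10 of the furanone quaternary, so it is cut first, as an oxidative enol-enol union held by an O1-Si-O8 bridge.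
Further cuts: the C8-O acyl bond, C11=C13 (carried as C11H-CH2OSi), the furanone ring (from a 4-hydroxy-2-ynone), C3-C4 and C3-C2 (CO between vinyl iodide and alkyne), C4=C5 (iodo-Wittig), C11-C13 (formaldehyde aldol) and C7-C8 (cuprate).
Forward order: the lactone ring is present from the start. C7, C11 and C5 are then elaborated, the chain is grown to C10/C14, the furanone closes (step 9), silicon closes an eleven-membered ring (step 10) and the carbocycle closes (step 11). C8 reduction, acylation and methylene unmasking follow.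
Stereochemistry: C6 comes from butenolide 1, C7 and C11 from anti additions on the lactone, and Z-C4=C5 from the Wittig step. C10 comes from face-selective transannular coupling (it is planar in 18), C8 from peripheral hydride attack, and C2' from acid 21.

Key step: step 11

Assumption: in 19 the C8 carbonyl is taken to stand across the ring with C6-C7-C8-C9 gauche, so that its open outer face is the one leading to the 8R alcohol.
Remark: 12 is used as the racemate, so 13, 14 and 15 are pairs of C10 epimers and their SMILES leave C10 open. The centre becomes planar in 17 and 18.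

Step 1
Reactants: 1 (S)-5-(hydroxymethyl)furan-2(5H)-one
Product: 2 (S)-5-[(tert-butyldimethylsilyloxy)methyl]furan-2(5H)-one
Conditions: TBSCl, imidazole, CH2Cl2, 0 °C → rt
Reagents that add atoms: tert-butyldimethylsilyl chloride CC(C)(C)[Si](C)(C)Cl
Why: Imidazole-promoted silyl ether formation at a primary alcohol is too mild to deprotonate the γ-position, so C6 keeps its configuration.

Step 2
Reactants: 2 (S)-5-[(tert-butyldimethylsilyloxy)methyl]furan-2(5H)-one
Product: 4 (4S,5S)-5-[(tert-butyldimethylsilyloxy)methyl]-4-(1-ethoxyvinyl)dihydrofuran-2(3H)-one, via trimethylsilyl ketene acetal 3 (not isolated)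
Conditions: CH2=CHOEt, t-BuLi, THF, −78 → 0 °C; CuI, Me2S, −40 °C; 2, TMSCl, −78 °C; aq NH4Cl/NH3; Et3N-washed silica
Reagents that add atoms: ethyl vinyl ether C=COCC; chlorotrimethylsilane C[Si](C)(C)Cl (silicon stays only in 3)
Why: TMSCl-accelerated conjugate addition of a Gilman cuprate bearing an α-alkoxyvinyl ligand (acyl anion equivalent) takes place anti to the C6 side chain, which sets C7 trans to C6 and brings in C8/C9 as a masked methyl ketone.

Step 3
Reactants: 4 (4S,5S)-5-[(tert-butyldimethylsilyloxy)methyl]-4-(1-ethoxyvinyl)dihydrofuran-2(3H)-one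
Product: 6 (3R,4S,5S)-5-[(tert-butyldimethylsilyloxy)methyl]-4-(1-ethoxyvinyl)-3-(hydroxymethyl)dihydrofuran-2(3H)-one, via lithium enolate 5 (not isolated)
Conditions: LDA, THF, −78 °C; CH2O (g, cracked paraformaldehyde), −78 → −30 °C; H2O
Reagents that add atoms: formaldehyde C=O; lithium diisopropylamide [Li]N(C(C)C)C(C)C (lithium stays only in 5)
Why: Aldol addition of the lactone lithium enolate to monomeric formaldehyde occurs anti to the C7 substituent and gives the trans C11 centre, which is erased in step 15; the enol ether is inert to base.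

Step 4
Reactants: 6 (3R,4S,5S)-5-[(tert-butyldimethylsilyloxy)methyl]-4-(1-ethoxyvinyl)-3-(hydroxymethyl)dihydrofuran-2(3H)-one
Product: 7 (3R,4S,5S)-5-[(tert-butyldimethylsilyloxy)methyl]-3-[(tert-butyldiphenylsilyloxy)methyl]-4-(1-ethoxyvinyl)dihydrofuran-2(3H)-one
Conditions: TBDPSCl, imidazole, DMF, rt
Reagents that add atoms: tert-butyldiphenylsilyl chloride CC(C)(C)[Si](Cl)(c1ccccc1)c1ccccc1
Why: Silyl ether formation puts on C13-O a group that should outlast the acid of steps 5 and 9 and the cerium(IV) of step 11, and that can be told apart from the TBS ether.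

Step 5
Reactants: 7 (3R,4S,5S)-5-[(tert-butyldimethylsilyloxy)methyl]-3-[(tert-butyldiphenylsilyloxy)methyl]-4-(1-ethoxyvinyl)dihydrofuran-2(3H)-one
Product: 9 (3R,4S,5S)-3-[(tert-butyldiphenylsilyloxy)methyl]-5-(hydroxymethyl)-4-(2-methyl-1,3-dioxolan-2-yl)dihydrofuran-2(3H)-one, via dioxolane TBS ether 8 (not isolated)
Conditions: HOCH2CH2OH (excess), CSA (cat.), MeCN/CH2Cl2, 0 °C → rt
Reagents that add atoms: ethylene glycol OCCO
Why: Acid-catalysed addition of the diol to the enol ether with loss of ethanol (transketalisation) gives the dioxolane quickly, and the same acidic alcoholic medium then solvolyses the primary TBS ether while the TBDPS ether stays; the trans C6/C7 arrangement keeps the freed alcohol away from C8.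

Step 6
Reactants: 9 (3R,4S,5S)-3-[(tert-butyldiphenylsilyloxy)methyl]-5-(hydroxymethyl)-4-(2-methyl-1,3-dioxolan-2-yl)dihydrofuran-2(3H)-one
Product: 10 (2S,3S,4R)-4-[(tert-butyldiphenylsilyloxy)methyl]-3-(2-methyl-1,3-dioxolan-2-yl)-5-oxotetrahydrofuran-2-carbaldehyde
Conditions: Dess-Martin periodinane, CH2Cl2, 0 °C → rt; used without storage
Reagents that add atoms: none
Why: Dess-Martin oxidation stops at the aldehyde under non-aqueous, nearly neutral conditions that spare the ketal, the silyl ether and the epimerisable C6 centre.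

Step 7
Reactants: 10 (2S,3S,4R)-4-[(tert-butyldiphenylsilyloxy)methyl]-3-(2-methyl-1,3-dioxolan-2-yl)-5-oxotetrahydrofuran-2-carbaldehyde
Product: 11 (3R,4S,5S)-3-[(tert-butyldiphenylsilyloxy)methyl]-5-[(Z)-2-iodoprop-1-enyl]-4-(2-methyl-1,3-dioxolan-2-yl)dihydrofuran-2(3H)-one
Conditions: EtPPh3I, n-BuLi, THF, rt; I2, −78 °C; NaHMDS, −20 °C; then 10, −78 °C
Reagents that add atoms: ethyltriphenylphosphonium iodide CC[P+](c1ccccc1)(c1ccccc1)c1ccccc1.[I-]; iodine II
Why: Wittig olefination with (1-iodoethylidene)triphenylphosphorane (Stork-Zhao type) is a kinetically controlled reaction of a non-stabilised ylide that places iodine cis to C6, giving the Z-iodide that maps onto the Z C4=C5 bond, and the low temperature limits enolisation at C6.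

Step 8
Reactants: 11 (3R,4S,5S)-3-[(tert-butyldiphenylsilyloxy)methyl]-5-[(Z)-2-iodoprop-1-enyl]-4-(2-methyl-1,3-dioxolan-2-yl)dihydrofuran-2(3H)-one; 12 but-3-yn-2-ol (racemic)
Product: 13 (3R,4S,5R)-3-[(tert-butyldiphenylsilyloxy)methyl]-5-[(1Z)-6-hydroxy-2-methyl-3-oxohept-1-en-4-ynyl]-4-(2-methyl-1,3-dioxolan-2-yl)dihydrofuran-2(3H)-one (C10 epimers)
Conditions: PdCl2(PPh3)2 (cat.), CuI (cat.), Et3N, THF, CO (1 atm), rt
Reagents that add atoms: carbon monoxide [C-]#[O+]
Why: Carbonylative Sonogashira coupling (oxidative addition with retention of alkene geometry, CO insertion, transfer of the copper acetylide) makes C3-C4 and C3-C2 in one operation and tolerates the free secondary alcohol.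

Step 9
Reactants: 13 (3R,4S,5R)-3-[(tert-butyldiphenylsilyloxy)methyl]-5-[(1Z)-6-hydroxy-2-methyl-3-oxohept-1-en-4-ynyl]-4-(2-methyl-1,3-dioxolan-2-yl)dihydrofuran-2(3H)-one
Product: 15 (3R,4S,5R)-4-acetyl-3-[(tert-butyldiphenylsilyloxy)methyl]-5-[(1Z)-2-(5-methyl-4-oxo-4,5-dihydrofuran-2-yl)prop-1-enyl]dihydrofuran-2(3H)-one (C10 epimers), via diethylamino enone 14 (not isolated)
Conditions: Et2NH, EtOH, rt; concentrate; 1 M HCl, THF, rt, under N2
Reagents that add atoms: water O (oxygen at C1 and at C8); diethylamine CCNCC (stays only in 14)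
Why: Aza-Michael addition to the ynone puts a heteroatom on C1, and acid hydrolysis then gives the C1,C3-diketone whose C10 hydroxyl cyclodehydrates onto C3 (the classical 3(2H)-furanone synthesis from 4-hydroxy-2-ynones), while the same acid cleaves the dioxolane to the C8 methyl ketone and leaves the TBDPS ether.

Step 10
Reactants: 15 (3R,4S,5R)-4-acetyl-3-[(tert-butyldiphenylsilyloxy)methyl]-5-[(1Z)-2-(5-methyl-4-oxo-4,5-dihydrofuran-2-yl)prop-1-enyl]dihydrofuran-2(3H)-one; 16 diisopropylsilyl bis(trifluoromethanesulfonate)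
Product: 18 cyclic diisopropylsilylene bis-enol ether (4Z,6R,7S,11R): eleven-membered ring in which O-Si(iPr)2-O links C8(=C9H2) to C1 of the 2-methylfuran and C13 carries OTBDPS, via furyloxysilyl triflate 17 (not isolated)
Conditions: 16 (1.0 equiv, syringe pump), Et3N, CH2Cl2 (ca. 2 mM), −78 → 0 °C; filtration through Et3N-washed silica
Reagents that add atoms: none
Why: This is silyl enol ether formation by soft enolisation with a silyl triflate and a tertiary amine: the furanone gains furan aromaticity and is silylated first to 17, its remaining Si-OTf then activates the C8 ketone intramolecularly at high dilution, the amine takes the unhindered C9 proton rather than the tertiary C7-H, and both C10 epimers of 15 converge on one planar furan.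

Step 11
Reactants: 18 cyclic diisopropylsilylene bis-enol ether
Product: 19 (4Z,6R,7S,10R,11R)-13-(tert-butyldiphenylsilyloxy)-3,10-epoxy-1,8-dioxogermacra-2,4-dien-12,6-olide
Conditions: CAN (2.2 equiv), NaHCO3 (4.4 equiv), MeCN, −30 → −10 °C
Reagents that add atoms: none
Why: Proposed new method: CAN takes one electron from the more electron-rich 3-siloxyfuran of 18, the terminal enol-ether carbon C9 adds to C10 of the radical cation, a second CAN oxidises the resulting α-siloxy radical at C8, and loss of the iPr2Si bridge frees the C1 and C8 carbonyls of 19. The closest known reaction type is the cerium(IV)-mediated intramolecular coupling of unsymmetrical dialkylsilyl bis-enol ethers to 1,4-diketones, which tolerates quaternary centres but has not been run with a siloxyfuran partner or across a macrocycle. The bond forms by 7-endo-trig closure of a transient 1,3-dioxa-2-silepane (Si, O, C8, C9, C10, C1, O) inside the eleven-membered silacycle, which is at the same time the 10-endo-trig closure of the carbocycle C1-C10, whose entropic price was already paid in step 10. C10 is the only new stereocentre and should be set as R by the substrate, because the trans-lactone fixes the C5-C6-C7-C8 torsion, allylic 1,3-strain across the Z C4=C5 bond turns H6 toward the furan, and the short O-Si-O strap then lets C9 reach only the Re face of C10. The step needs site selectivity for C10 over C2, the other neighbour of C1; this is secured electronically, since C10 is the β-carbon of the enol silane and its bonding leaves a doubly oxygen-stabilised cation, and by strain, since bonding at C2 would close an eight-membered carbocycle. Bicarbonate buffering at low temperature guards the bis-enol ether against protodesilylation, and the TBDPS ether, the lactone and the product dienone should be oxidised far more slowly than the siloxyfuran.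

Step 12
Reactants: 19 (4Z,6R,7S,10R,11R)-13-(tert-butyldiphenylsilyloxy)-3,10-epoxy-1,8-dioxogermacra-2,4-dien-12,6-olide
Product: 20 (4Z,6R,7R,8R,10R,11R)-13-(tert-butyldiphenylsilyloxy)-3,10-epoxy-8-hydroxy-1-oxogermacra-2,4-dien-12,6-olide
Conditions: NaBH4, MeOH/CH2Cl2, −40 °C
Reagents that add atoms: none
Why: In this borohydride reduction the saturated C8 ketone is far more electrophilic than the vinylogous-ester C1 carbonyl or the lactone, and because the inner face of the carbonyl is shielded by the ring, hydride should arrive from the periphery anti to the C7-C6 ring bond (Felkin-Anh sense) and set C8 as R.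

Step 13
Reactants: 20 (4Z,6R,7R,8R,10R,11R)-13-(tert-butyldiphenylsilyloxy)-3,10-epoxy-8-hydroxy-1-oxogermacra-2,4-dien-12,6-olide; 21 (S)-2-methylbutanoic acid
Product: 23 (4Z,6R,7R,8R,10R,11R)-13-(tert-butyldiphenylsilyloxy)-3,10-epoxy-8-[(S)-2-methylbutanoyloxy]-1-oxogermacra-2,4-dien-12,6-olide, via mixed anhydride 22 (not isolated)
Conditions: 21, 2,4,6-trichlorobenzoyl chloride, Et3N, toluene, rt; then 20, DMAP, rt
Reagents that add atoms: 2,4,6-trichlorobenzoyl chloride O=C(Cl)c1c(Cl)cc(Cl)cc1Cl (aroyl group stays only in 22)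
Why: Yamaguchi esterification acylates hindered secondary alcohols with retention at C8 and, at room temperature, should not disturb the α-centre of the acid.

Step 14
Reactants: 23 (4Z,6R,7R,8R,10R,11R)-13-(tert-butyldiphenylsilyloxy)-3,10-epoxy-8-[(S)-2-methylbutanoyloxy]-1-oxogermacra-2,4-dien-12,6-olide
Product: 24 (4Z,6R,7R,8R,10R,11R)-3,10-epoxy-13-hydroxy-8-[(S)-2-methylbutanoyloxy]-1-oxogermacra-2,4-dien-12,6-olide
Conditions: HF·pyridine, pyridine, THF, 0 °C → rt
Reagents that add atoms: none
Why: Fluoride cleavage of the silyl ether in an acidic buffer avoids the basic conditions that could cause retro-aldol loss of formaldehyde or acyl migration, and it leaves ester, lactone and furanone untouched.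

Step 15
Reactants: 24 (4Z,6R,7R,8R,10R,11R)-3,10-epoxy-13-hydroxy-8-[(S)-2-methylbutanoyloxy]-1-oxogermacra-2,4-dien-12,6-olide
Product: 26 (4Z,6R,7R,8R,10R)-3,10-epoxy-8-[(S)-2-methylbutanoyloxy]-1-oxogermacra-2,4,11(13)-trien-12,6-olide (CNP0174601.1), via mesylate 25 (not isolated)
Conditions: MsCl, Et3N, CH2Cl2, 0 °C; then DBU, 0 °C
Reagents that add atoms: methanesulfonyl chloride CS(=O)(=O)Cl (stays only in 25)
Why: Mesylation followed by E1cB elimination of the β-mesyloxy lactone is the standard unmasking of an α-methylene-γ-butyrolactone; it removes the auxiliary C11 centre and is short and cold enough to leave C2' and C7 alone.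

Compound list
1 | (S)-5-(hydroxymethyl)furan-2(5H)-one | O=C1O[C@@H](C=C1)CO | starting material
2 | (S)-5-[(tert-butyldimethylsilyloxy)methyl]furan-2(5H)-one | O=C1O[C@@H](C=C1)CO[Si](C)(C)C(C)(C)C | intermediate
3 | (2S,3S)-2-[(tert-butyldimethylsilyloxy)methyl]-3-(1-ethoxyvinyl)-5-(trimethylsilyloxy)-2,3-dihydrofuran (ketene acetal, not isolated) | C[Si](C)(C)OC1=C[C@H](C(=C)OCC)[C@@H](CO[Si](C)(C)C(C)(C)C)O1 | intermediate
4 | (4S,5S)-5-[(tert-butyldimethylsilyloxy)methyl]-4-(1-ethoxyvinyl)dihydrofuran-2(3H)-one | O=C1O[C@H](CO[Si](C)(C)C(C)(C)C)[C@@H](C(=C)OCC)C1 | intermediate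
5 | lithium enolate of 4 (not isolated) | [Li+].[O-]C1=C[C@H](C(=C)OCC)[C@@H](CO[Si](C)(C)C(C)(C)C)O1 | intermediate
6 | (3R,4S,5S)-5-[(tert-butyldimethylsilyloxy)methyl]-4-(1-ethoxyvinyl)-3-(hydroxymethyl)dihydrofuran-2(3H)-one | O=C1O[C@H](CO[Si](C)(C)C(C)(C)C)[C@@H](C(=C)OCC)[C@@H]1CO | intermediate
7 | (3R,4S,5S)-5-[(tert-butyldimethylsilyloxy)methyl]-3-[(tert-butyldiphenylsilyloxy)methyl]-4-(1-ethoxyvinyl)dihydrofuran-2(3H)-one | O=C1O[C@H](CO[Si](C)(C)C(C)(C)C)[C@@H](C(=C)OCC)[C@@H]1CO[Si](c2ccccc2)(c3ccccc3)C(C)(C)C | intermediate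
8 | (3R,4S,5S)-5-[(tert-butyldimethylsilyloxy)methyl]-3-[(tert-butyldiphenylsilyloxy)methyl]-4-(2-methyl-1,3-dioxolan-2-yl)dihydrofuran-2(3H)-one (not isolated) | O=C1O[C@H](CO[Si](C)(C)C(C)(C)C)[C@@H](C2(C)OCCO2)[C@@H]1CO[Si](c3ccccc3)(c4ccccc4)C(C)(C)C | intermediate
9 | (3R,4S,5S)-3-[(tert-butyldiphenylsilyloxy)methyl]-5-(hydroxymethyl)-4-(2-methyl-1,3-dioxolan-2-yl)dihydrofuran-2(3H)-one | O=C1O[C@H](CO)[C@@H](C2(C)OCCO2)[C@@H]1CO[Si](c3ccccc3)(c4ccccc4)C(C)(C)C | intermediate
10 | (2S,3S,4R)-4-[(tert-butyldiphenylsilyloxy)methyl]-3-(2-methyl-1,3-dioxolan-2-yl)-5-oxotetrahydrofuran-2-carbaldehyde | O=C1O[C@H](C=O)[C@@H](C2(C)OCCO2)[C@@H]1CO[Si](c3ccccc3)(c4ccccc4)C(C)(C)C | intermediate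
11 | (3R,4S,5S)-3-[(tert-butyldiphenylsilyloxy)methyl]-5-[(Z)-2-iodoprop-1-enyl]-4-(2-methyl-1,3-dioxolan-2-yl)dihydrofuran-2(3H)-one | O=C1O[C@H](/C=C(/C)I)[C@@H](C2(C)OCCO2)[C@@H]1CO[Si](c3ccccc3)(c4ccccc4)C(C)(C)C | intermediate
12 | but-3-yn-2-ol (racemic) | C#CC(C)O | starting material
13 | (3R,4S,5R)-3-[(tert-butyldiphenylsilyloxy)methyl]-5-[(1Z)-6-hydroxy-2-methyl-3-oxohept-1-en-4-ynyl]-4-(2-methyl-1,3-dioxolan-2-yl)dihydrofuran-2(3H)-one (C10 epimers) | O=C1O[C@H](/C=C(/C)C(=O)C#CC(C)O)[C@@H](C2(C)OCCO2)[C@@H]1CO[Si](c3ccccc3)(c4ccccc4)C(C)(C)C | intermediate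
14 | C1-diethylamino enone from 13 (C10 epimers, enamine geometry open, not isolated) | O=C1O[C@H](/C=C(/C)C(=O)C=C(N(CC)CC)C(C)O)[C@@H](C2(C)OCCO2)[C@@H]1CO[Si](c3ccccc3)(c4ccccc4)C(C)(C)C | intermediate
15 | (3R,4S,5R)-4-acetyl-3-[(tert-butyldiphenylsilyloxy)methyl]-5-[(1Z)-2-(5-methyl-4-oxo-4,5-dihydrofuran-2-yl)prop-1-enyl]dihydrofuran-2(3H)-one (C10 epimers) | O=C1O[C@H](/C=C(/C)C2=CC(=O)C(C)O2)[C@@H](C(C)=O)[C@@H]1CO[Si](c3ccccc3)(c4ccccc4)C(C)(C)C | intermediate
16 | diisopropylsilyl bis(trifluoromethanesulfonate) | CC(C)[Si](OS(=O)(=O)C(F)(F)F)(OS(=O)(=O)C(F)(F)F)C(C)C | starting material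
17 | 2-methylfuran-3-yloxy(diisopropyl)silyl triflate with free C8 methyl ketone (not isolated) | O=C1O[C@H](/C=C(/C)c2cc(O[Si](C(C)C)(C(C)C)OS(=O)(=O)C(F)(F)F)c(C)o2)[C@@H](C(C)=O)[C@@H]1CO[Si](c3ccccc3)(c4ccccc4)C(C)(C)C | intermediate
18 | cyclic diisopropylsilylene bis-enol ether (4Z,6R,7S,11R), key-step precursor | C=C1O[Si](C(C)C)(C(C)C)Oc2cc(oc2C)/C(C)=C\[C@H]3OC(=O)[C@@H](CO[Si](c4ccccc4)(c5ccccc5)C(C)(C)C)[C@H]13 | intermediate
19 | (4Z,6R,7S,10R,11R)-13-(tert-butyldiphenylsilyloxy)-3,10-epoxy-1,8-dioxogermacra-2,4-dien-12,6-olide, key-step product | CC(C)(C)[Si](c4ccccc4)(c5ccccc5)OC[C@@H]1C(=O)O[C@@H]2/C=C(/C)C3=CC(=O)[C@@](C)(CC(=O)[C@@H]12)O3 | intermediate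
20 | (4Z,6R,7R,8R,10R,11R)-13-(tert-butyldiphenylsilyloxy)-3,10-epoxy-8-hydroxy-1-oxogermacra-2,4-dien-12,6-olide | CC(C)(C)[Si](c4ccccc4)(c5ccccc5)OC[C@@H]1C(=O)O[C@@H]2/C=C(/C)C3=CC(=O)[C@@](C)(C[C@@H](O)[C@@H]12)O3 | intermediate
21 | (S)-2-methylbutanoic acid | OC(=O)[C@@H](C)CC | starting material
22 | (S)-2-methylbutanoic 2,4,6-trichlorobenzoic anhydride (not isolated) | O=C(OC(=O)[C@@H](C)CC)c1c(Cl)cc(Cl)cc1Cl | intermediate
23 | (4Z,6R,7R,8R,10R,11R)-13-(tert-butyldiphenylsilyloxy)-3,10-epoxy-8-[(S)-2-methylbutanoyloxy]-1-oxogermacra-2,4-dien-12,6-olide | CC(C)(C)[Si](c4ccccc4)(c5ccccc5)OC[C@@H]1C(=O)O[C@@H]2/C=C(/C)C3=CC(=O)[C@@](C)(C[C@@H](OC(=O)[C@@H](C)CC)[C@@H]12)O3 | intermediate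
24 | (4Z,6R,7R,8R,10R,11R)-3,10-epoxy-13-hydroxy-8-[(S)-2-methylbutanoyloxy]-1-oxogermacra-2,4-dien-12,6-olide | OC[C@@H]1C(=O)O[C@@H]2/C=C(/C)C3=CC(=O)[C@@](C)(C[C@@H](OC(=O)[C@@H](C)CC)[C@@H]12)O3 | intermediate
25 | C13 methanesulfonate of 24 (not isolated) | CS(=O)(=O)OC[C@@H]1C(=O)O[C@@H]2/C=C(/C)C3=CC(=O)[C@@](C)(C[C@@H](OC(=O)[C@@H](C)CC)[C@@H]12)O3 | intermediate
26 | (4Z,6R,7R,8R,10R)-3,10-epoxy-8-[(S)-2-methylbutanoyloxy]-1-oxogermacra-2,4,11(13)-trien-12,6-olide (CNP0174601.1) | C=C1C(=O)O[C@@H]2/C=C(/C)C3=CC(=O)[C@@](C)(C[C@@H](OC(=O)[C@@H](C)CC)[C@@H]12)O3 | target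

Total step count: 15. Longest linear sequence: 15 steps (1 → 26); 12, 16 and 21 enter as purchased.

Steps most likely to fail

1. Step 11 (Proposed new method).
- **What may go wrong:** the bis-enol ether may be protodesilylated before electron transfer. The furan radical cation may be captured by nitrate, or the dienylfuran over-oxidised. The two furan faces at C10 may be poorly discriminated.
- **Fallback:** the same bond is made by polar alkylation with known chemistry, setting out from 15. One equivalent of TIPSOTf/Et3N (CH2Cl2, −78 °C) should silylate only the easily enolised furanone and give the 3-(triisopropylsilyloxy)furan methyl ketone F1. Kinetic deprotonation at C9 (LiHMDS, THF, −78 °C) and quenching of the lithium enolate with iodine should give the iodomethyl ketone F2. Slow addition of F2 to CsF in MeCN at high dilution unmasks the furanone enolate, which is alkylated at C10 by the α-iodo ketone. C2-alkylation of 3(2H)-furanone enolates by reactive halides is established. The route is rejoined at 19.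

2. Step 10.
- **What may go wrong:** intermolecular Si-O bond formation may lead to oligomers. Enolisation toward C7 may be followed by β-elimination of the lactone carboxylate. Both carbonyls may be silylated by separate silicon reagents.
- **Fallback:** two discrete hard-enolate silylations replace the soft double enolisation, again from 15. One equivalent of KHMDS (THF, −78 °C) removes the most acidic proton (C10-H), and the furanolate is cannulated into excess iPr2SiCl2. Evaporation of the excess reagent leaves the chloro(diisopropyl)silyl furyl ether F3. Slow addition of F3 to LiHMDS in dilute THF at −78 °C generates the kinetic C9 enolate, which closes onto Si-Cl. The route is rejoined at 18.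

3. Step 12.
- **What may go wrong:** hydride may be delivered to the other carbonyl face if the ring adopts a different conformation. The lactone acyl group may also migrate to the new C8 alkoxide.
- **Fallback:** C8 is inverted in the ester-forming step. The reduction of 19 is accepted as giving the 8S alcohol F4. Mitsunobu esterification of F4 with acid 21 (PPh3, DIAD, toluene, 0 °C → rt) forms the C8-O bond with inversion and replaces steps 12 and 13. The route is rejoined at 23.

Further compounds
F1 | step 11 | (3R,4S,5R)-4-acetyl-3-[(tert-butyldiphenylsilyloxy)methyl]-5-[(1Z)-2-(5-methyl-4-triisopropylsilyloxyfuran-2-yl)prop-1-enyl]dihydrofuran-2(3H)-one | O=C1O[C@H](/C=C(/C)c2cc(O[Si](C(C)C)(C(C)C)C(C)C)c(C)o2)[C@@H](C(C)=O)[C@@H]1CO[Si](c3ccccc3)(c4ccccc4)C(C)(C)C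
F2 | step 11 | (3R,4S,5R)-3-[(tert-butyldiphenylsilyloxy)methyl]-4-(iodoacetyl)-5-[(1Z)-2-(5-methyl-4-triisopropylsilyloxyfuran-2-yl)prop-1-enyl]dihydrofuran-2(3H)-one | O=C1O[C@H](/C=C(/C)c2cc(O[Si](C(C)C)(C(C)C)C(C)C)c(C)o2)[C@@H](C(=O)CI)[C@@H]1CO[Si](c3ccccc3)(c4ccccc4)C(C)(C)C
F3 | step 10 | (3R,4S,5R)-4-acetyl-3-[(tert-butyldiphenylsilyloxy)methyl]-5-[(1Z)-2-{4-[chloro(diisopropyl)silyloxy]-5-methylfuran-2-yl}prop-1-enyl]dihydrofuran-2(3H)-one | O=C1O[C@H](/C=C(/C)c2cc(O[Si](Cl)(C(C)C)C(C)C)c(C)o2)[C@@H](C(C)=O)[C@@H]1CO[Si](c3ccccc3)(c4ccccc4)C(C)(C)C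
F4 | step 12 | (4Z,6R,7R,8S,10R,11R)-13-(tert-butyldiphenylsilyloxy)-3,10-epoxy-8-hydroxy-1-oxogermacra-2,4-dien-12,6-olide | CC(C)(C)[Si](c4ccccc4)(c5ccccc5)OC[C@@H]1C(=O)O[C@@H]2/C=C(/C)C3=CC(=O)[C@@](C)(C[C@H](O)[C@@H]12)O3
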